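Late on, the grey run stands still with about 7.00% of its free monomer unreacted at 0.51 M of transfer agent, while the teal run stops lower, near 1.55%, at 0.32 M.

in all of them: pre-initiator 7.7 mM; impurity 1.5 mM

| flask | free monomer | transfer agent | remark | time |
|---|---|---|---|---|
| teal | 0.77 M (fed, over 2.5 h) | 0.32 M | run made earlier; the fed solution adds 0.50 times the starting volume |  |
| grey | 0.77 M (fed, over 2.5 h) | 0.51 M | run made earlier; the fed solution adds 0.50 times the starting volume |  |
| green | 1.2 M (fed, over 2.5 h) | 0.231 M | run made earlier; the fed solution adds 0.50 times the starting volume |  |
| flask | 0.77 M (fed, over 2.5 h) | 0.231 M | the fed solution adds 0.50 times the starting volume | 50 h |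

| run | time / h | monomer in chains / % | free monomer / % |
|---|---|---|---|
| teal | 6.00 | 72.4 | 27.2 |
| teal | 12.0 | 93.2 | 6.9 |
| teal | 20.0 | 98.1 | 0.9 |
| teal | 25.0 | 97.9 | 3.3 |
| teal | 30.0 | 97.5 | 2.0 |
| teal | 40.0 | 98.0 | 0 |
| grey | 6.00 | 63.2 | 38.7 |
| grey | 12.0 | 85.1 | 14.6 |
| grey | 20.0 | 92.1 | 7.8 |
| grey | 25.0 | 91.8 | 6.5 |
| grey | 30.0 | 93.7 | 6.9 |
| grey | 40.0 | 94.0 | 6.8 |
| green | 4.00 | 53.0 | 46.9 |
| green | 10.0 | 95.5 | 5.9 |
| green | 20.0 | 98.4 | 0.8 |
| green | 30.0 | 100.0 | 0 |
| green | 40.0 | 98.9 | 1.1 |

(readings scatter by 1 percentage point)

- every charge counts on the volume at the start, and the solution that is fed holds the whole dose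
- the average divides the monomer in chains by the number of chains begun, living and dead together
- the earlier runs do not show the number of chains; that part of a forecast is a guess

1. average number of monomer units in a chain (chains begun, living or dead) at 50 h
2. part of the free monomer that has reacted at 50 h

Take living ends as what eats the monomer and the agent as what kills them. The agent far outnumbers any ends, so take each end's chance of dying per hour as proportional to the agent (pseudo-first-order). Free monomer loses a share per hour proportional to the ends present. Divide one rate by the other and time drops out. With pre-initiator and impurity held as charged, one figure stays fixed. Grey gives 1.36 M for this stopping product, the agent charge times the logarithm of monomer charged over monomer left.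

Test it on teal: it predicts 1.44% left against the reading of 1.55%, inside the scatter of 1 percentage point. For the flask, at 0.231 M of agent, it gives 0.282% left, so 99.7% reacted.

The runs stop, so I take a killed end as restarting nothing. Chains begun then come from pre-initiator less impurity, 6.20 mM on the starting volume, and my dp is 124. The weak link is that count, which supposes the pre-initiator has finished turning over by 50 h.

The forecast differs from my dp: it says 3.3 and 99%, reasoning that “Chains begun are roughly agent plus initiator minus impurity”. The flask gives dp 132 and 99.8% reacted.

    free monomer + initiator → living end + monomer in chains (k = 0.357 M⁻¹ min⁻¹)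
    free monomer + living end → monomer in chains + living end, rate k2*[living end]*[free monomer] (k = 6.33 M⁻¹ min⁻¹)
    living end + transfer agent → dead chain (kL = 0.0274 M⁻¹ min⁻¹)
    initiator + impurity → spent initiator (k = 51.2 M⁻¹ min⁻¹)
    pre-initiator → initiator (k = 0.00228 min⁻¹)

In this flask 0.24% of the free monomer is left at 50.0 h, against the product's 0.282%. Reforging the link, chains begun stand at 5.82 mM on the starting volume, with 0.368 mM of initiator still unused. At 3.93 h free monomer has a half-life of 1.9 h by growth on living ends, far shorter than 23 d by reaction with initiator. Growth is then using it 280 times as fast. With 0.447 M of transfer agent, this flask's reacted part has moved by 4 points, and the stopping product, counted from its own 0.282%, puts that move at 4.5 points.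

The readings were computed from invented constants.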